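**Strategy.** Ring F is built last by a [3+3] benzannulation, so the crowded ring E oxygen does not have to be arylated a fifth time. Ring F carries that oxygen on C1 and hydroxyls on C3, C4 and C5. Its C1/C6/C5 unit therefore matches a 3-aryloxypropynoate, and its C2/C3/C4 unit matches a 4-benzyloxyacetoacetate. One operation (Michael addition, Claisen closure, aromatisation) forms C1–C2 and C4–C5 and places all four ring F oxygens. The precursor is the benzyl propynoate whose alkyne terminus bears the C4 oxygen of ring E of the permethylated five-ring fragment A–E. That fragment is grown by four repeats of an Ullmann coupling and hydrogenolysis pair.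

Key step: step 13

**Assumption:** rings are lettered A (2,4,6-trioxygenated end) to F (3,4,5-trioxygenated end), ring F is numbered from C1, the carbon bound to the ring E oxygen, and the target has no stereocentre, so no step needs stereocontrol. Compounds 1, 3, 12 and 17 are taken as catalogue compounds.

**Notation:** ring A is 2,4,6-trimethoxyphenyl. Each of rings B–E is a 3,5-dimethoxy-1,4-phenylene unit. Its C1 oxygen comes from the preceding ring. Its C4 oxygen, which lies between the two methoxy groups, leads to the next ring or to the named end group.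

**Design choices**
- The alkyne partner 16 is an ynol ether, with the ring E oxygen on an sp carbon, conjugated to an ester.
- Both ester groups in the key step are benzyl. The alkoxide expelled on ring closure then matches the surviving ester, so no ester scrambling occurs.
- The C2 ester later leaves by hydrogenolysis and mild decarboxylation. This avoids forcing saponification of a doubly ortho-substituted ester.
- The base is a non-nucleophilic amide added in two portions. A free alkoxide could displace the aryloxide from the oxygen-bearing alkyne carbon.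
- Benzyl groups are removed before BBr3 is used, so no benzyl cation can alkylate the electron-rich rings.
- In 20 the benzyloxy group lies between the two hydroxyls. It is at C4 in ring F numbering and at position 3 of the benzoate.

**Step 1**
Reactants: 1 4-bromo-2,6-dimethoxyphenol
Product: 2 2-(benzyloxy)-5-bromo-1,3-dimethoxybenzene
Conditions: BnBr (1.1 equiv), K2CO3, DMF, 50 °C
Reagents that add atoms: benzyl bromide, BrCc1ccccc1
Why: Williamson ether synthesis, in which the phenoxide of 1 is alkylated by an unhindered benzylic bromide while the aryl bromide is inert to carbonate.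

**Step 2**
Reactants: 3 2,4,6-trimethoxyphenol; 2 2-(benzyloxy)-5-bromo-1,3-dimethoxybenzene
Product: 4 two-ring benzyl ether A–B, 2-[4-(benzyloxy)-3,5-dimethoxyphenoxy]-1,3,5-trimethoxybenzene
Conditions: CuI (10 mol %), picolinic acid (20 mol %), K3PO4 (2 equiv), DMSO, 90 °C, Ar
Reagents that add atoms: none
Why: Ullmann-type diaryl ether synthesis, since the CuI/picolinic acid system accepts 2,6-disubstituted phenols and the bromide of 2 has two free ortho positions, so all crowding lies on the nucleophile.

**Step 3**
Reactants: 4 two-ring benzyl ether A–B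
Product: 5 two-ring phenol A–B, 2,6-dimethoxy-4-(2,4,6-trimethoxyphenoxy)phenol
Conditions: H2 (1 atm), 10% Pd/C, EtOAc–MeOH, rt
Reagents that add atoms: none
Why: Catalytic hydrogenolysis cleaves only the benzylic C–O bond, because diaryl ethers and aryl methyl ethers are inert to H2 over Pd/C at room temperature.

**Step 4**
Reactants: 5 two-ring phenol A–B; 2 2-(benzyloxy)-5-bromo-1,3-dimethoxybenzene
Product: 6 three-ring benzyl ether A–C (OBn on C4 of ring C)
Conditions: CuI (10 mol %), picolinic acid (20 mol %), K3PO4 (2 equiv), DMSO, 90 °C, Ar
Reagents that add atoms: none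
Why: Ullmann-type diaryl ether synthesis on a phenol whose local environment (two ortho methoxy groups) is the same as in step 2, so the same reactivity is expected.

**Step 5**
Reactants: 6 three-ring benzyl ether A–C
Product: 7 three-ring phenol A–C (OH on C4 of ring C)
Conditions: H2 (1 atm), 10% Pd/C, EtOAc–MeOH, rt
Reagents that add atoms: none
Why: Catalytic hydrogenolysis of the single benzyl aryl ether, with no other reducible group in the molecule.

**Step 6**
Reactants: 7 three-ring phenol A–C; 2 2-(benzyloxy)-5-bromo-1,3-dimethoxybenzene
Product: 8 four-ring benzyl ether A–D (OBn on C4 of ring D)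
Conditions: CuI (10 mol %), picolinic acid (20 mol %), K3PO4 (2 equiv), DMSO, 90 °C, Ar
Reagents that add atoms: none
Why: Ullmann-type diaryl ether synthesis in which the reacting phenol terminus is unchanged and the added chain is remote from the copper centre.

**Step 7**
Reactants: 8 four-ring benzyl ether A–D
Product: 9 four-ring phenol A–D (OH on C4 of ring D)
Conditions: H2 (1 atm), 10% Pd/C, THF–MeOH, rt
Reagents that add atoms: none
Why: Catalytic hydrogenolysis of the terminal benzyl ether, with THF added only to keep the larger oligomer in solution.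

**Step 8**
Reactants: 9 four-ring phenol A–D; 2 2-(benzyloxy)-5-bromo-1,3-dimethoxybenzene
Product: 10 five-ring benzyl ether A–E (OBn on C4 of ring E)
Conditions: CuI (15 mol %), picolinic acid (30 mol %), K3PO4 (2 equiv), DMSO, 95 °C, Ar
Reagents that add atoms: none
Why: Ullmann-type diaryl ether synthesis, fourth repeat, run with an excess of the cheap bromide 2 so that the valuable phenol is consumed.

**Step 9**
Reactants: 10 five-ring benzyl ether A–E
Product: 11 five-ring phenol A–E (OH on C4 of ring E)
Conditions: H2 (1 atm), 10% Pd/C, THF–MeOH, rt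
Reagents that add atoms: none
Why: Catalytic hydrogenolysis frees the ring E phenol without touching the four diaryl ether bonds or the eleven methyl ethers.

**Step 10**
Reactants: 11 five-ring phenol A–E; 12 trichloroethylene
Product: 13 (E)-1,2-dichlorovinyl ether of the five-ring phenol
Conditions: 12 (2 equiv), K2CO3, DMF, 70 °C
Reagents that add atoms: none
Why: Known vinylation of phenols, in which base removes HCl from 12 to give dichloroacetylene in solution and the phenoxide adds to it in anti fashion, so the crowded oxygen meets a slim linear electrophile and the E isomer results.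

**Step 11**
Reactants: 13 (E)-1,2-dichlorovinyl ether of the five-ring phenol
Product: 16 benzyl 3-aryloxypropynoate of fragment A–E, via chloroethynyl ether 14 (not isolated), via lithium acetylide 15 (not isolated)
Conditions: n-C4H9Li (2.2 equiv), THF, −78 °C; ClCO2CH2C6H5 (1.5 equiv), −78 to −20 °C; pH 7 buffer, Et3N-deactivated silica
Reagents that add atoms: benzyl chloroformate, O=C(Cl)OCc1ccccc1
Why: Known dichlorovinyl ether to ynol ether sequence, in which the first n-C4H9Li removes the vinyl proton and LiCl is lost to give 14, the second exchanges chlorine for lithium to give 15, and the acetylide is acylated by the chloroformate, all at −78 °C where ring lithiation of methoxyarenes is slow.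

**Step 12**
Reactants: 17 ethyl 4-(benzyloxy)-3-oxobutanoate
Product: 18 benzyl 4-(benzyloxy)-3-oxobutanoate
Conditions: BnOH (2 equiv), DMAP (0.2 equiv), toluene, reflux, EtOH distilled off
Reagents that add atoms: benzyl alcohol, OCc1ccccc1
Why: DMAP-catalysed transesterification of a β-keto ester, which runs through the acylketene or acylpyridinium pathway open to such esters and is driven by removal of ethanol.

**Step 13**
Reactants: 16 benzyl 3-aryloxypropynoate of fragment A–E; 18 benzyl 4-(benzyloxy)-3-oxobutanoate
Product: 20 six-ring benzyl 3-(benzyloxy)-2,4-dihydroxy-6-aryloxybenzoate (ring F closed), via Michael adduct 19 (not isolated)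
Conditions: 18 (1.1 equiv), NaN(SiMe3)2 (1.05 equiv), THF, −78 to 0 °C; add 16, 0 °C to rt; then NaN(SiMe3)2 (2.5 equiv), −78 °C to rt; 1 M HCl quench
Reagents that add atoms: none
Why: The monoenolate of 18, formed at its most acidic carbon C2, adds in Michael fashion to the alkyne carbon of 16 that carries the ring E oxygen (the β-position of the ynoate), and proton transfer gives the delocalised dienolate of 19, whose charge protects the aryloxy-bearing carbon from addition–elimination and lets the two enoate geometries interconvert. The second portion of NaN(SiMe3)2 then deprotonates the benzyloxy-bearing C4 of the keto ester part, and this carbanion attacks the ynoate-derived benzyl ester with loss of benzyl oxide in a Claisen (Dieckmann-type) acylation. Ring F closes in a 6-(enolendo)-exo-trig mode, which is favoured, and the cyclohexadienone formed tautomerises irreversibly to the resorcinol bis-phenoxide, so aromatisation drives the sequence. The closest known reaction type is the Michael–Claisen [3+3] benzannulation of β-keto ester or acetonedicarboxylate enolates with alkynoates to give resorcylates, applied here to an alkynoate with an aryloxy group at the acceptor carbon. No stereocentre is formed. Three selectivities are needed: attack through C2 before C4 (secured by forming only the monoenolate first, since a dianion would start at C4 and place the benzyloxy group next to C1), C- over O-acylation (secured by the strong amide base, which creates the C4 carbanion before the enolate oxygen can close a 2-pyranone) and retention of the aryloxy group (secured by the absence of any nucleophilic base while neutral 16 is present).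

**Step 14**
Reactants: 20 six-ring benzyl 3-(benzyloxy)-2,4-dihydroxy-6-aryloxybenzoate
Product: 22 six-ring ether whose ring F is a free 3,4,5-trihydroxyphenyl group (rings A–E permethylated), via carboxylic acid 21 (not isolated)
Conditions: H2 (1 atm), 10% Pd/C, THF–MeOH, rt; filter under Ar; degassed dioxane–H2O, 90 °C
Reagents that add atoms: none
Why: Hydrogenolysis removes the benzyl ether and the benzyl ester together, and acid 21, which has oxygen donors ortho, ortho and para to the carboxyl carbon, loses CO2 on mild heating by ipso-protonation (protodecarboxylation typical of phloroglucinol-type acids).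

**Step 15**
Reactants: 22 six-ring ether with free ring F triol
Product: 23 target hexamer CNP0187343.0
Conditions: BBr3 (25 equiv), CH2Cl2, −78 °C to rt, Ar; ice-water; EtOAc extraction; Sephadex LH-20, degassed MeOH
Reagents that add atoms: none
Why: Lewis acid ether cleavage, in which BBr3 binds each methoxy oxygen and bromide attacks the methyl carbon, while the diaryl ether bonds offer no sp3 carbon for attack and survive.

**Compound list**
1 | 4-bromo-2,6-dimethoxyphenol | COc1cc(Br)cc(OC)c1O | starting material
2 | 2-(benzyloxy)-5-bromo-1,3-dimethoxybenzene | COc1cc(Br)cc(OC)c1OCc2ccccc2 | intermediate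
3 | 2,4,6-trimethoxyphenol | COc1cc(OC)c(O)c(OC)c1 | starting material
4 | two-ring benzyl ether A–B | COc1cc(OC)c(Oc2cc(OC)c(OCc3ccccc3)c(OC)c2)c(OC)c1 | intermediate
5 | two-ring phenol A–B | COc1cc(OC)c(Oc2cc(OC)c(O)c(OC)c2)c(OC)c1 | intermediate
6 | three-ring benzyl ether A–C | COc1cc(OC)c(Oc2cc(OC)c(Oc3cc(OC)c(OCc4ccccc4)c(OC)c3)c(OC)c2)c(OC)c1 | intermediate
7 | three-ring phenol A–C | COc1cc(OC)c(Oc2cc(OC)c(Oc3cc(OC)c(O)c(OC)c3)c(OC)c2)c(OC)c1 | intermediate
8 | four-ring benzyl ether A–D | COc1cc(OC)c(Oc2cc(OC)c(Oc3cc(OC)c(Oc4cc(OC)c(OCc5ccccc5)c(OC)c4)c(OC)c3)c(OC)c2)c(OC)c1 | intermediate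
9 | four-ring phenol A–D | COc1cc(OC)c(Oc2cc(OC)c(Oc3cc(OC)c(Oc4cc(OC)c(O)c(OC)c4)c(OC)c3)c(OC)c2)c(OC)c1 | intermediate
10 | five-ring benzyl ether A–E | COc1cc(OC)c(Oc2cc(OC)c(Oc3cc(OC)c(Oc4cc(OC)c(Oc5cc(OC)c(OCc6ccccc6)c(OC)c5)c(OC)c4)c(OC)c3)c(OC)c2)c(OC)c1 | intermediate
11 | five-ring phenol A–E | COc1cc(OC)c(Oc2cc(OC)c(Oc3cc(OC)c(Oc4cc(OC)c(Oc5cc(OC)c(O)c(OC)c5)c(OC)c4)c(OC)c3)c(OC)c2)c(OC)c1 | intermediate
12 | trichloroethylene | ClC=C(Cl)Cl | starting material
13 | (E)-1,2-dichlorovinyl ether of 11 | Cl/C=C(/Cl)Oc1c(OC)cc(Oc2c(OC)cc(Oc3c(OC)cc(Oc4c(OC)cc(Oc5c(OC)cc(OC)cc5OC)cc4OC)cc3OC)cc2OC)cc1OC | intermediate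
14 | chloroethynyl ether of 11 (not isolated) | ClC#COc1c(OC)cc(Oc2c(OC)cc(Oc3c(OC)cc(Oc4c(OC)cc(Oc5c(OC)cc(OC)cc5OC)cc4OC)cc3OC)cc2OC)cc1OC | intermediate
15 | lithium aryloxyacetylide of 11 (not isolated) | [Li]C#COc1c(OC)cc(Oc2c(OC)cc(Oc3c(OC)cc(Oc4c(OC)cc(Oc5c(OC)cc(OC)cc5OC)cc4OC)cc3OC)cc2OC)cc1OC | intermediate
16 | benzyl 3-aryloxyprop-2-ynoate of fragment A–E (oxygen of ring E C4 on the alkyne) | O=C(OCc6ccccc6)C#COc1c(OC)cc(Oc2c(OC)cc(Oc3c(OC)cc(Oc4c(OC)cc(Oc5c(OC)cc(OC)cc5OC)cc4OC)cc3OC)cc2OC)cc1OC | intermediate
17 | ethyl 4-(benzyloxy)-3-oxobutanoate | CCOC(=O)CC(=O)COCc1ccccc1 | starting material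
18 | benzyl 4-(benzyloxy)-3-oxobutanoate | O=C(CC(=O)COCc1ccccc1)OCc2ccccc2 | intermediate
19 | dibenzyl (2E)-3-aryloxy-4-[(benzyloxy)acetyl]pent-2-enedioate (not isolated; drawn neutral as the isomer that can close; present as its dienolate, so C4 and the alkene geometry are labile) | O=C(OCc6ccccc6)/C=C(/Oc1c(OC)cc(Oc2c(OC)cc(Oc3c(OC)cc(Oc4c(OC)cc(Oc5c(OC)cc(OC)cc5OC)cc4OC)cc3OC)cc2OC)cc1OC)C(C(=O)OCc7ccccc7)C(=O)COCc8ccccc8 | intermediate
20 | six-ring compound, ring F = 3,5-dihydroxy-4-benzyloxy-2-(benzyloxycarbonyl)phenyl | COc1cc(OC)c(Oc2cc(OC)c(Oc3cc(OC)c(Oc4cc(OC)c(Oc5cc(OC)c(Oc6cc(O)c(OCc7ccccc7)c(O)c6C(=O)OCc8ccccc8)c(OC)c5)c(OC)c4)c(OC)c3)c(OC)c2)c(OC)c1 | intermediate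
21 | six-ring 2,3,4-trihydroxy-6-aryloxybenzoic acid (not isolated) | COc1cc(OC)c(Oc2cc(OC)c(Oc3cc(OC)c(Oc4cc(OC)c(Oc5cc(OC)c(Oc6cc(O)c(O)c(O)c6C(=O)O)c(OC)c5)c(OC)c4)c(OC)c3)c(OC)c2)c(OC)c1 | intermediate
22 | six-ring ether, ring F = 3,4,5-trihydroxyphenyl, rings A–E permethylated | COc1cc(OC)c(Oc2cc(OC)c(Oc3cc(OC)c(Oc4cc(OC)c(Oc5cc(OC)c(Oc6cc(O)c(O)c(O)c6)c(OC)c5)c(OC)c4)c(OC)c3)c(OC)c2)c(OC)c1 | intermediate
23 | CNP0187343.0, fully deprotected hexamer | Oc1cc(O)c(Oc2cc(O)c(Oc3cc(O)c(Oc4cc(O)c(Oc5cc(O)c(Oc6cc(O)c(O)c(O)c6)c(O)c5)c(O)c4)c(O)c3)c(O)c2)c(O)c1 | target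

**Total step count:** 15. **Longest linear sequence:** 14 (steps 1–11 and 13–15; step 12 is a one-step side branch).

**Steps most likely to fail**

**Step 13.**
- What may go wrong: the conjugate addition may stall, because the oxygen lone pair weakens the acceptor.
- The aryloxide may be expelled by addition–elimination.
- The enolate oxygen may acylate faster than C4, closing a lactone in place of the carbocycle.

The fallback gives up ring construction and makes the last diaryl ether by coupling. It sets out from five-ring phenol 11. This is coupled under the conditions of step 8 with purchased 5-bromo-1,2,3-trimethoxybenzene to give the permethylated six-ring ether F1. Exhaustive BBr3 cleavage of its fourteen methyl ethers, as in step 15, comes back to the route at 23.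

**Step 11.**
- What may go wrong: ring metalation may compete with removal of the vinyl proton.
- The acetylide may attack the newly formed ester a second time.
- The electron-rich triple bond may be hydrated during work-up and chromatography.

The fallback reaches the same Michael adduct by vinylic substitution, without organolithium reagents and without an isolated ynol ether. Purchased 3,3-dichloroacrylic acid is alkylated with BnBr and K2CO3 to benzyl 3,3-dichloroacrylate F2. The sequence then sets out from 11, whose potassium phenoxide (K2CO3, DMF) displaces one chloride of F2 by addition–elimination. This gives benzyl 3-aryloxy-3-chloroacrylate F3 as an E/Z mixture, and both isomers converge in the next operation. The sodium enolate of 18 then displaces the remaining chloride, which is the better leaving group. This comes back to the route at adduct 19, which is closed to 20 in the same flask with the second base charge of step 13.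

**Step 15.**
- What may go wrong: ether cleavage may stall as boron phenoxide aggregates precipitate.
- The polar, air-sensitive product may be lost by oxidation during isolation.
- Separation from congeners that keep a methyl ether may fail at the free phenol stage.

The fallback changes the isolation strategy to capture and release. It sets out from 22. After the BBr3 treatment and aqueous quench, the crude phenol mixture is not purified but acetylated (Ac2O, pyridine) to the tetradecaacetate F4. This is a stable, non-polar compound that can be chromatographed on silica, and incompletely demethylated fractions can be resubmitted. Degassed HCl in MeOH then removes the acetates by transesterification and comes back to the route at 23.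

**Further compounds**
F1 | step 13 | permethylated six-ring ether (ring F = 3,4,5-trimethoxyphenyl) | COc1cc(OC)c(Oc2cc(OC)c(Oc3cc(OC)c(Oc4cc(OC)c(Oc5cc(OC)c(Oc6cc(OC)c(OC)c(OC)c6)c(OC)c5)c(OC)c4)c(OC)c3)c(OC)c2)c(OC)c1
F2 | step 11 | benzyl 3,3-dichloroacrylate | O=C(OCc1ccccc1)C=C(Cl)Cl
F3 | step 11 | benzyl 3-aryloxy-3-chloroacrylate of fragment A–E (E/Z mixture) | O=C(OCc6ccccc6)C=C(Cl)Oc1c(OC)cc(Oc2c(OC)cc(Oc3c(OC)cc(Oc4c(OC)cc(Oc5c(OC)cc(OC)cc5OC)cc4OC)cc3OC)cc2OC)cc1OC
F4 | step 15 | tetradecaacetate of 23 | CC(=O)Oc1cc(OC(C)=O)c(Oc2cc(OC(C)=O)c(Oc3cc(OC(C)=O)c(Oc4cc(OC(C)=O)c(Oc5cc(OC(C)=O)c(Oc6cc(OC(C)=O)c(OC(C)=O)c(OC(C)=O)c6)c(OC(C)=O)c5)c(OC(C)=O)c4)c(OC(C)=O)c3)c(OC(C)=O)c2)c(OC(C)=O)c1
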